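Ring A, the cycloheptene made of C2, C3, C4, C5, C6, C12 and C15 (heavy atoms counted along the target SMILES), holds a C2=C3 methyl alkene and a quaternary C12 next to the C15 stereocentre: the imprint of a (4+3) adduct. The route therefore cuts C4–C5 and C12–C15. A cyclic vinyl diazo ketone (C5, C6, C12 with ring B) and an (E)-3-methyl-1,3-diene (C2, C3, C4, C15, C16) are joined by rhodium-carbenoid cyclopropanation and Cope shift, which closes ring A on ring B and sets C15 in one operation. The C16 iodide is later added as a radical to a ring C/D enone built from 2-methylcyclohexane-1,3-dione.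

Key step: step 6

Remarks on the chemistry (assumptions):
- Atom labels C1 to O34 follow the order of the heavy atoms in the target SMILES and are used for all intermediates.
- The target SMILES places O28 and C21 on the same face of ring C (cis-fused oxepane) and the C18 side chain cis to the C20 methyl group; the route is planned for this relative configuration.
- The enantiomer of Rh2(PTAD)4 that gives the drawn configuration with the ketone carbenoid is used in step 6. The face required is the one that gives (1R,3S)-9; the sense of induction is checked in a trial run.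
- C23 is carried as a mixture of both epimers from step 18 to step 23; they converge on the ketone in step 24.

Step 1
Reactants: 1 1,4-dioxaspiro[4.4]nonan-7-one
Product: 2 7-(propan-2-ylidene)-1,4-dioxaspiro[4.4]nonane
Conditions: i-PrPPh3I, KHMDS, THF, 0 °C; then 1, −78 → 23 °C
Reagents that add atoms: isopropyltriphenylphosphonium iodide, CC(C)[P+](c1ccccc1)(c1ccccc1)c1ccccc1.[I-]
Why: Wittig olefination places the tetrasubstituted alkene exocyclic at C6 without ambiguity; the ylide is added cold to outrun enolisation of the β-ketal ketone.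

Step 2
Reactants: 2 7-(propan-2-ylidene)-1,4-dioxaspiro[4.4]nonane
Product: 3 3-(propan-2-ylidene)cyclopentan-1-one
Conditions: PPTS, acetone/H2O, 23 °C
Reagents that add atoms: water, O
Why: Mild acid-catalysed acetal hydrolysis frees the ketone while the tetrasubstituted β,γ-alkene stays out of conjugation, so that the CH2 between carbonyl and alkene (C5) is the one doubly activated position for step 3.

Step 3
Reactants: 3 3-(propan-2-ylidene)cyclopentan-1-one
Product: 5 2-diazo-3-(propan-2-ylidene)cyclopentan-1-one, via trifluoroacetyl diketone 4 (not isolated)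
Conditions: LiHMDS, THF, −78 °C; CF3CO2CH2CF3; then MsN3, Et3N, H2O, MeCN, 23 °C
Reagents that add atoms: 2,2,2-trifluoroethyl trifluoroacetate, O=C(OCC(F)(F)F)C(F)(F)F (atoms in 4 only); methanesulfonyl azide, CS(=O)(=O)N=[N+]=[N-]
Why: Detrifluoroacetylative (Regitz-type) diazo transfer: LiHMDS removes the most acidic proton at C5, the exocyclic dienolate is C-acylated there, and the activated 1,3-diketone 4 exchanges its trifluoroacetyl group for the diazo group, which fixes the vinyl diazo ketone as the isopropylidene isomer.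

Step 4
Reactants: 6 (E)-3-methylpent-2-en-4-yn-1-ol
Product: 7 (E)-3-methylpent-2-en-4-yn-1-yl acetate
Conditions: Ac2O, pyridine, DMAP, CH2Cl2, 0 °C
Reagents that add atoms: acetic anhydride, CC(=O)OC(C)=O
Why: Acetylation of the primary alcohol under nucleophilic catalysis; the ester rather than a silyl ether is chosen because it deactivates the C16–H bonds toward carbenoid insertion in step 6.

Step 5
Reactants: 7 (E)-3-methylpent-2-en-4-yn-1-yl acetate
Product: 8 (E)-3-methylpenta-2,4-dien-1-yl acetate
Conditions: H2 (1 atm), Pd/CaCO3 poisoned with Pb(OAc)2 (Lindlar catalyst), quinoline, hexane, 23 °C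
Reagents that add atoms: none
Why: Semihydrogenation over poisoned palladium stops at the terminal alkene and leaves the E-trisubstituted alkene and the allylic ester untouched.

Step 6
Reactants: 5 2-diazo-3-(propan-2-ylidene)cyclopentan-1-one; 8 (E)-3-methylpenta-2,4-dien-1-yl acetate
Product: 10 [(5R)-4,4,6-trimethyl-1-oxo-1,2,3,4,5,8-hexahydroazulen-5-yl]methyl acetate, via divinylcyclopropane 9 (not isolated)
Conditions: 5 added slowly to 8 (3 equiv) and Rh2(PTAD)4 (1 mol %, enantiomer giving (1R,3S)-9), PhCF3/hexanes, 0 → 23 °C; then toluene, 100 °C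
Reagents that add atoms: none
Why: Proposed new method: the divalent-rhodium carbenoid from 5 adds to the monosubstituted C3=C4 alkene of 8 to give the cis-divinylcyclopropane 9 (alkenyl group syn to the isopropylidene-bearing C6, anti to the carbonyl), whose boat [3,3] shift breaks C3–C5 and joins C12 to C15; the closest known reaction type is the tandem cyclopropanation and Cope rearrangement of acyclic vinyldiazoacetates and vinyl diazo ketones with dienes, which has not been shown for a cyclic vinyl diazo ketone with a fully substituted vinyl terminus. Ring A closes in a formal (4+3) mode, the diene giving C2, C3, C4 and C15 and the carbenoid C5, C6 and C12, by a concerted suprafacial six-electron shift of the spiro-fused divinylcyclopropane onto ring B. C15 is the only new stereocentre: the chiral catalyst chooses the enantioface of C3=C4 in the cyclopropanation and the stereospecific boat shift relays C3 to C15, the E alkene keeping the acetoxymethyl group outside the boat. Site selectivity for the terminal alkene over the trisubstituted one follows from the steric demand of donor/acceptor carbenoids, and the acetate deactivates the allylic C16–H bonds toward insertion. The spiro geometry holds the isopropylidene π bond parallel to the breaking cyclopropane bond, so heating to about 100 °C should suffice although one methyl group on C12 points into the boat. The phthalimido catalyst is preferred to a prolinate one because the latter are reliable only with ester acceptors.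

Step 7
Reactants: 10 [(5R)-4,4,6-trimethyl-1-oxo-1,2,3,4,5,8-hexahydroazulen-5-yl]methyl acetate
Product: 11 [(5R)-6,7-epoxy-4,4,6-trimethyl-1-oxo-1,2,3,4,5,6,7,8-octahydroazulen-5-yl]methyl acetate (C2–C3 epoxide; both faces)
Conditions: mCPBA, NaHCO3, CH2Cl2, 0 °C
Reagents that add atoms: 3-chloroperbenzoic acid, OOC(=O)c1cccc(Cl)c1
Why: Prilezhaev epoxidation by the electrophilic peracid selects the electron-rich C2=C3 alkene over the enone alkene and so masks C2=C3 for step 9; both epoxide faces are acceptable because the oxygen is removed in step 11.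

Step 8
Reactants: 11 C2–C3 epoxide of 10
Product: 12 [(1S,5R)-6,7-epoxy-1-hydroxy-4,4,6-trimethyl-1,2,3,4,5,6,7,8-octahydroazulen-5-yl]methyl acetate
Conditions: (R)-2-methyl-CBS-oxazaborolidine (20 mol %), catecholborane, toluene, −78 °C
Reagents that add atoms: none
Why: Corey–Bakshi–Shibata reduction: the catalyst, not the remote C15 centre, fixes C9, the fully substituted enone carbon C5 acting as the large group, so the (R)-catalyst should give the (S)-allylic alcohol with its hydroxyl on the face anti to C16.

Step 9
Reactants: 12 epoxy allylic alcohol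
Product: 13 [(1S,3aS,5R,8aS)-6,7-epoxy-1-hydroxy-4,4,6-trimethyldecahydroazulen-5-yl]methyl acetate
Conditions: [Ir(cod)(PCy3)(py)]PF6 (10 mol %), H2 (1–10 atm), CH2Cl2, 23 °C
Reagents that add atoms: none
Why: Hydroxyl-directed hydrogenation: the iridium cation bound to the C9 hydroxyl delivers both hydrogens to one face of the tetrasubstituted C5=C6 alkene, which sets C5 and C6 cis to the hydroxyl (cis ring fusion, H5 and H6 syn to H15), and no other alkene is present to compete.

Step 10
Reactants: 13 epoxy alcohol
Product: 14 [(3aS,5R,8aS)-6,7-epoxy-4,4,6-trimethyl-1-oxodecahydroazulen-5-yl]methyl acetate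
Conditions: Dess–Martin periodinane, NaHCO3, CH2Cl2, 23 °C
Reagents that add atoms: none
Why: Dess–Martin oxidation of the secondary alcohol under buffered, non-epimerising conditions returns the ketone with the cis ring fusion intact.

Step 11
Reactants: 14 epoxy ketone
Product: 15 [(3aS,5R,8aS)-4,4,6-trimethyl-1-oxo-1,2,3,3a,4,5,8,8a-octahydroazulen-5-yl]methyl acetate
Conditions: NaI, Zn, NaOAc, AcOH, 0 → 23 °C
Reagents that add atoms: none
Why: Deoxygenation of the epoxide through the iodohydrin and zinc-induced β-elimination regenerates the C2=C3 alkene in its only possible position; the buffered medium should leave C5 unchanged.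

Step 12
Reactants: 15 cis-fused ketone
Product: 16 [(3aS,5R,8aS)-4,4,6-trimethyl-1-methylidene-1,2,3,3a,4,5,8,8a-octahydroazulen-5-yl]methyl acetate
Conditions: Zn, CH2Br2, TiCl4, THF/CH2Cl2, 0 → 23 °C
Reagents that add atoms: dibromomethane, BrCBr
Why: Lombardo methylenation with the non-basic zinc–titanium methylene reagent converts the ketone to the exocyclic alkene without epimerising C5 and does not touch the acetate.

Step 13
Reactants: 16 exocyclic alkene
Product: 19 (1S,3aS,5R,8aS)-5-(hydroxymethyl)-1,4,4,6-tetramethyl-1,2,3,3a,4,5,8,8a-octahydroazulen-1-ol, via organomercurial acetate 17 (not isolated), via hydroxy acetate 18 (not isolated)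
Conditions: Hg(OAc)2, THF/H2O, 0 °C; then 3 M NaOH, NaBH4, 0 → 23 °C
Reagents that add atoms: mercury diacetate, CC(=O)O[Hg]OC(C)=O (atoms in 17 only); water, O
Why: Markovnikov oxymercuration–demercuration picks the 1,1-disubstituted alkene over the trisubstituted C2=C3 alkene and brings water to C9 from the convex face of the cis-fused bicycle, so the hydroxyl ends cis to H5 (the epimer that methyl addition to ketone 15 would not give); the alkaline borohydride work-up also saponifies the acetate.

Step 14
Reactants: 19 diol
Product: 20 (1S,3aS,5R,8aS)-5-(iodomethyl)-1,4,4,6-tetramethyl-1,2,3,3a,4,5,8,8a-octahydroazulen-1-ol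
Conditions: I2, PPh3, imidazole, CH2Cl2, 0 → 23 °C
Reagents that add atoms: iodine, [I][I]
Why: Appel reaction converts the primary alcohol to the iodide while the tertiary alcohol is too hindered to form the alkoxyphosphonium ion.

Step 15
Reactants: 21 2-methylcyclohexane-1,3-dione
Product: 22 3-(2,2-dimethylhydrazinylidene)-2-methylcyclohexan-1-one
Conditions: Me2NNH2, AcOH (cat.), toluene, reflux (water removed)
Reagents that add atoms: 1,1-dimethylhydrazine, CN(C)N
Why: Condensation of one carbonyl group with the hydrazine gives the vinylogous hydrazide, whose anion is a soft carbon nucleophile at C19.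

Step 16
Reactants: 22 keto hydrazone; 23 5-bromo-2-methylpent-2-ene
Product: 25 2-methyl-2-(4-methylpent-3-en-1-yl)cyclohexane-1,3-dione, via alkylated hydrazone 24 (not isolated)
Conditions: KH, THF, 0 °C; 23, 60 °C; then Cu(OAc)2, THF/H2O, 23 °C
Reagents that add atoms: water, O
Why: C-Alkylation of the potassium salt of the keto hydrazone with the unactivated primary bromide builds the quaternary C19 (the dione itself would alkylate on oxygen), and copper-assisted hydrolysis returns the symmetrical dione.

Step 17
Reactants: 25 alkylated dione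
Product: 26 (2R,3R)-3-hydroxy-2-methyl-2-(4-methylpent-3-en-1-yl)cyclohexan-1-one
Conditions: (S)-2-methyl-CBS-oxazaborolidine (20 mol %), catecholborane (1 equiv), toluene, −78 → −40 °C
Reagents that add atoms: none
Why: Corey–Bakshi–Shibata desymmetrisation: the (S)-catalyst should form the (R)-carbinol and reduce, of the two enantiotopic carbonyl groups, the one where this coincides with hydride attack from the methyl side of C19, so that the hydroxyl (O28) ends cis to the homoprenyl chain.

Step 18
Reactants: 26 ketol
Product: 28 (3RS,5aR,9aR)-3-hydroxy-2,2,5a-trimethyloctahydro-1-benzoxepin-6(2H)-one, via organomercurial chloride 27 (not isolated)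
Conditions: Hg(OCOCF3)2, MeNO2, −20 °C; aq NaCl; then NaBH4 (1 equiv), O2, DMF, −20 °C
Reagents that add atoms: mercury bis(trifluoroacetate), O=C(O[Hg]OC(=O)C(F)(F)F)C(F)(F)F and sodium chloride, [Na+].[Cl-] (atoms in 27 only); dioxygen, O=O
Why: Intramolecular alkoxymercuration is Markovnikov, so the C29 hydroxyl attacks the tertiary C25 terminus (seven-membered, endo) and the cis relation of hydroxyl and chain gives the cis-fused oxepane; oxidative demercuration then traps the C23 radical with oxygen (both epimers), the limited borohydride at low temperature sparing the hindered ketone.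

Step 19
Reactants: 28 hydroxy ketone
Product: 29 (3RS,5aS,9aR)-2,2,5a-trimethyl-6-methylidenedecahydro-1-benzoxepin-3-ol
Conditions: Ph3PCH3Br, KOtBu (3 equiv each), toluene, 80 °C
Reagents that add atoms: methyltriphenylphosphonium bromide, C[P+](c1ccccc1)(c1ccccc1)c1ccccc1.[Br-]
Why: Wittig methylenation of the hindered C18 ketone (excess ylide, heat, the free alcohol carried as its alkoxide) introduces C17; no epimerisable centre is adjacent.

Step 20
Reactants: 29 exocyclic alkene
Product: 30 (5aS,9aR)-2,2,5a-trimethyl-6-methylidenedecahydro-1-benzoxepine-3,7-diol (epimers at C3 and C7)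
Conditions: SeO2 (cat.), t-BuOOH, CH2Cl2, 23 °C
Reagents that add atoms: selenium dioxide, O=[Se]=O (oxygen carrier); tert-butyl hydroperoxide, CC(C)(C)OO
Why: Selenium dioxide ene reaction and [2,3]-shift hydroxylate the only allylic CH2 (C32), C19 being quaternary; the configuration of the new carbinol is irrelevant.

Step 21
Reactants: 30 allylic alcohol
Product: 31 (3RS,5aS,9aR)-3-hydroxy-2,2,5a-trimethyl-6-methylideneoctahydro-1-benzoxepin-7(2H)-one
Conditions: MnO2, CH2Cl2, 23 °C
Reagents that add atoms: none
Why: MnO2 oxidises the allylic alcohol selectively over the saturated C23 alcohol and gives the α-methylene ketone, which is used at once.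

Step 22
Reactants: 20 ring A/B iodide; 31 ring C/D enone
Product: 32 (3RS,5aS,6S,9aR)-3-hydroxy-6-{2-[(1S,3aS,5R,8aS)-1-hydroxy-1,4,4,6-tetramethyl-1,2,3,3a,4,5,8,8a-octahydroazulen-5-yl]ethyl}-2,2,5a-trimethyloctahydro-1-benzoxepin-7(2H)-one
Conditions: (Me3Si)3SiH, AIBN, toluene, 80 °C (slow addition); then DBU, CH2Cl2, 23 °C; separation, recycling of the C18 epimer
Reagents that add atoms: none
Why: Giese radical conjugate addition: the primary C16 radical from 20 adds to the unhindered methylene terminus C17 of 31 and the α-keto radical takes hydrogen from the silane; C18 is epimerisable, so the epimers are equilibrated with DBU, the one with the side chain trans to C21 is collected and the other is returned to the base, the position of this equilibrium being uncertain because the cis-fused bicycle has two accessible chairs.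

Step 23
Reactants: 32 coupled ketone
Product: 33 (3RS,5aS,6S,7R,9aR)-6-{2-[(1S,3aS,5R,8aS)-1-hydroxy-1,4,4,6-tetramethyl-1,2,3,3a,4,5,8,8a-octahydroazulen-5-yl]ethyl}-2,2,5a,7-tetramethyldecahydro-1-benzoxepine-3,7-diol
Conditions: MeMgBr (excess), CeCl3, THF, −78 → 0 °C
Reagents that add atoms: methylmagnesium bromide, C[Mg]Br
Why: 1,2-Addition of the organocerium reagent (low basicity, so C18 is not enolised): axial approach to C32 is blocked by the syn-axial substituent on C19, so methyl enters equatorially in the chair with the C18 chain equatorial and the new hydroxyl is axial and cis to that chain.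

Step 24
Reactants: 33 triol
Product: 34 (5aS,6S,7R,9aR)-7-hydroxy-6-{2-[(1S,3aS,5R,8aS)-1-hydroxy-1,4,4,6-tetramethyl-1,2,3,3a,4,5,8,8a-octahydroazulen-5-yl]ethyl}-2,2,5a,7-tetramethyloctahydro-1-benzoxepin-3(2H)-one (target)
Conditions: Dess–Martin periodinane, NaHCO3, CH2Cl2, 23 °C
Reagents that add atoms: none
Why: Dess–Martin oxidation of the only secondary alcohol converges both C23 epimers on the ketone; the two tertiary alcohols and the alkene are inert.

Compound list
1 | 1,4-dioxaspiro[4.4]nonan-7-one | O=C1CCC2(C1)OCCO2 | starting material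
2 | 7-(propan-2-ylidene)-1,4-dioxaspiro[4.4]nonane | CC(C)=C1CCC2(C1)OCCO2 | intermediate
3 | 3-(propan-2-ylidene)cyclopentan-1-one | CC(C)=C1CCC(=O)C1 | intermediate
4 | 3-(propan-2-ylidene)-2-(trifluoroacetyl)cyclopentan-1-one | CC(C)=C1CCC(=O)C1C(=O)C(F)(F)F | intermediate (not isolated)
5 | 2-diazo-3-(propan-2-ylidene)cyclopentan-1-one | [N-]=[N+]=C1C(=O)CCC1=C(C)C | intermediate
6 | (E)-3-methylpent-2-en-4-yn-1-ol | C#C/C(C)=C/CO | starting material
7 | (E)-3-methylpent-2-en-4-yn-1-yl acetate | C#C/C(C)=C/COC(C)=O | intermediate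
8 | (E)-3-methylpenta-2,4-dien-1-yl acetate | C=C/C(C)=C/COC(C)=O | intermediate
9 | (2E)-3-[(1R,3S)-4-oxo-7-(propan-2-ylidene)spiro[2.4]heptan-1-yl]but-2-en-1-yl acetate | O=C1CCC(=C(C)C)[C@@]12C[C@@H]2/C(C)=C/COC(C)=O | intermediate (not isolated)
10 | [(5R)-4,4,6-trimethyl-1-oxo-1,2,3,4,5,8-hexahydroazulen-5-yl]methyl acetate | CC1=CCC2=C(CCC2=O)C(C)(C)[C@@H]1COC(C)=O | intermediate
11 | C2–C3 epoxide of 10 (both epoxide faces) | CC12OC1CC3=C(CCC3=O)C(C)(C)[C@@H]2COC(C)=O | intermediate
12 | [(1S,5R)-6,7-epoxy-1-hydroxy-4,4,6-trimethyl-1,2,3,4,5,6,7,8-octahydroazulen-5-yl]methyl acetate | CC12OC1CC3=C(CC[C@@H]3O)C(C)(C)[C@@H]2COC(C)=O | intermediate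
13 | [(1S,3aS,5R,8aS)-6,7-epoxy-1-hydroxy-4,4,6-trimethyldecahydroazulen-5-yl]methyl acetate (cis-fused) | CC12OC1C[C@H]3[C@H](CC[C@@H]3O)C(C)(C)[C@@H]2COC(C)=O | intermediate
14 | [(3aS,5R,8aS)-6,7-epoxy-4,4,6-trimethyl-1-oxodecahydroazulen-5-yl]methyl acetate | CC12OC1C[C@H]3[C@H](CCC3=O)C(C)(C)[C@@H]2COC(C)=O | intermediate
15 | [(3aS,5R,8aS)-4,4,6-trimethyl-1-oxo-1,2,3,3a,4,5,8,8a-octahydroazulen-5-yl]methyl acetate | CC1=CC[C@H]2[C@H](CCC2=O)C(C)(C)[C@@H]1COC(C)=O | intermediate
16 | [(3aS,5R,8aS)-4,4,6-trimethyl-1-methylidene-1,2,3,3a,4,5,8,8a-octahydroazulen-5-yl]methyl acetate | CC1=CC[C@H]2[C@H](CCC2=C)C(C)(C)[C@@H]1COC(C)=O | intermediate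
17 | acetoxymercuriomethyl carbinol from 16 (C9 hydroxyl cis to H5; HgOAc on C10) | CC1=CC[C@H]2[C@H](CC[C@]2(C[Hg]OC(C)=O)O)C(C)(C)[C@@H]1COC(C)=O | intermediate (not isolated)
18 | [(1S,3aS,5R,8aS)-1-hydroxy-1,4,4,6-tetramethyl-1,2,3,3a,4,5,8,8a-octahydroazulen-5-yl]methyl acetate | CC1=CC[C@H]2[C@H](CC[C@]2(C)O)C(C)(C)[C@@H]1COC(C)=O | intermediate (not isolated)
19 | (1S,3aS,5R,8aS)-5-(hydroxymethyl)-1,4,4,6-tetramethyl-1,2,3,3a,4,5,8,8a-octahydroazulen-1-ol | CC1=CC[C@H]2[C@H](CC[C@]2(C)O)C(C)(C)[C@@H]1CO | intermediate
20 | (1S,3aS,5R,8aS)-5-(iodomethyl)-1,4,4,6-tetramethyl-1,2,3,3a,4,5,8,8a-octahydroazulen-1-ol | CC1=CC[C@H]2[C@H](CC[C@]2(C)O)C(C)(C)[C@@H]1CI | intermediate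
21 | 2-methylcyclohexane-1,3-dione | CC1C(=O)CCCC1=O | starting material
22 | 3-(2,2-dimethylhydrazinylidene)-2-methylcyclohexan-1-one | CN(C)N=C1CCCC(=O)C1C | intermediate
23 | 5-bromo-2-methylpent-2-ene | CC(C)=CCCBr | starting material
24 | 3-(2,2-dimethylhydrazinylidene)-2-methyl-2-(4-methylpent-3-en-1-yl)cyclohexan-1-one (racemic) | CN(C)N=C1CCCC(=O)C1(C)CCC=C(C)C | intermediate (not isolated)
25 | 2-methyl-2-(4-methylpent-3-en-1-yl)cyclohexane-1,3-dione | CC(C)=CCCC1(C)C(=O)CCCC1=O | intermediate
26 | (2R,3R)-3-hydroxy-2-methyl-2-(4-methylpent-3-en-1-yl)cyclohexan-1-one | CC(C)=CCC[C@@]1(C)C(=O)CCC[C@H]1O | intermediate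
27 | (5aR,9aR)-3-(chloromercurio)-2,2,5a-trimethyloctahydro-1-benzoxepin-6(2H)-one (C23 epimers) | O=C1[C@]2(C)CCC([Hg]Cl)C(C)(C)O[C@@H]2CCC1 | intermediate (not isolated)
28 | (3RS,5aR,9aR)-3-hydroxy-2,2,5a-trimethyloctahydro-1-benzoxepin-6(2H)-one | O=C1[C@]2(C)CCC(O)C(C)(C)O[C@@H]2CCC1 | intermediate
29 | (3RS,5aS,9aR)-2,2,5a-trimethyl-6-methylidenedecahydro-1-benzoxepin-3-ol | C=C1[C@]2(C)CCC(O)C(C)(C)O[C@@H]2CCC1 | intermediate
30 | (5aS,9aR)-2,2,5a-trimethyl-6-methylidenedecahydro-1-benzoxepine-3,7-diol (epimers at C3 and C7) | C=C1[C@]2(C)CCC(O)C(C)(C)O[C@@H]2CCC1O | intermediate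
31 | (3RS,5aS,9aR)-3-hydroxy-2,2,5a-trimethyl-6-methylideneoctahydro-1-benzoxepin-7(2H)-one | C=C1[C@]2(C)CCC(O)C(C)(C)O[C@@H]2CCC1=O | intermediate
32 | coupled hydroxy ketone (5aS,6S,9aR; C23 epimers) | CC1=CC[C@H]2[C@H](CC[C@]2(C)O)C(C)(C)[C@@H]1CC[C@H]1[C@]2(C)CCC(O)C(C)(C)O[C@@H]2CCC1=O | intermediate
33 | triol (5aS,6S,7R,9aR; C23 epimers) | CC1=CC[C@H]2[C@H](CC[C@]2(C)O)C(C)(C)[C@@H]1CC[C@H]1[C@]2(C)CCC(O)C(C)(C)O[C@@H]2CC[C@@]1(C)O | intermediate
34 | CNP0194989.5, (5aS,6S,7R,9aR)-7-hydroxy-6-{2-[(1S,3aS,5R,8aS)-1-hydroxy-1,4,4,6-tetramethyl-1,2,3,3a,4,5,8,8a-octahydroazulen-5-yl]ethyl}-2,2,5a,7-tetramethyloctahydro-1-benzoxepin-3(2H)-one | CC1=CC[C@H]2[C@H](CC[C@]2(C)O)C(C)(C)[C@@H]1CC[C@H]1[C@]2(C)CCC(=O)C(C)(C)O[C@@H]2CC[C@@]1(C)O | target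

Total step count: 24
Longest linear sequence: 15 steps (steps 1–3, 6–14, 22–24, from 1 to 34)

Steps most likely to fail

1. Step 6 (proposed new method). The carbenoid may be lost to dimerisation, to hydrogen shift from the isopropylidene methyl groups or to reaction at its vinylogous position before it cyclopropanates. Enantioface selection may be poor with a ketone acceptor, and the Cope shift may stall. The fallback moves the same bond construction onto the carbenoid class for which the tandem reaction and its enantiocontrol are established, and closes ring B afterwards. It sets out from diene 8. Rh2(R-DOSP)4 and methyl 2-diazo-4-methylpent-3-enoate F1 (from methyl 4-methylpent-3-enoate, 4-acetamidobenzenesulfonyl azide and DBU), followed by heating, should give methyl (4R)-4-(acetoxymethyl)-3,3,5-trimethylcyclohepta-1,5-diene-1-carboxylate F2. Me(MeO)NH·HCl and i-PrMgCl convert the ester to the Weinreb amide and cleave the acetate, giving the hydroxy amide F3. Vinylmagnesium bromide gives the divinyl ketone F4. Nazarov cyclisation (BF3·OEt2, CH2Cl2) closes ring B to the hydroxy enone F5, and acetylation (Ac2O, pyridine) returns to the route at 10.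

2. Step 18. Ring closure may take the six-membered (exo) course or be intercepted by the counter-ion, the alkoxymercuration may revert during work-up, and the C18 ketone may be reduced during demercuration. The fallback sets out from 26 and uses a bromonium-induced cyclisation followed by a separate radical oxygenation. 2,4,4,6-Tetrabromocyclohexa-2,5-dien-1-one in MeNO2 at 0 °C should give (5aR,9aR)-3-bromo-2,2,5a-trimethyloctahydro-1-benzoxepin-6(2H)-one F6 by Markovnikov opening of the bromonium ion. Bu3SnH under dry air then turns the C–Br bond into C–OH through the C23 radical without any hydride that could touch the ketone, and the sequence returns to the route at 28.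

3. Step 22. The C16 radical may be reduced before it adds, and the base equilibrium at C18 may favour the wrong epimer. The fallback replaces thermodynamic control by reagent-controlled protonation. It sets out from 20 and 31, which are joined as before. The whole adduct mixture, including the C18 epimer of 32, F7, is treated with TMSCl, NaI and Et3N in MeCN to give the tris(trimethylsilyl) compound F8, the C18=C32 silyl enol ether with both alcohols silylated. Protonation of F8 at −78 °C with the Lewis-acid-assisted chiral Brønsted acid SnCl4·(R)-BINOL, or its mirror image, whichever delivers the proton to the face syn to C21, followed by mild acid work-up that removes the silyl ethers, returns to the route at 32.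

Further compounds
F1 | step 6 | methyl 2-diazo-4-methylpent-3-enoate | COC(=O)C(=[N+]=[N-])C=C(C)C
F2 | step 6 | methyl (4R)-4-(acetoxymethyl)-3,3,5-trimethylcyclohepta-1,5-diene-1-carboxylate | CC1=CCC(C(=O)OC)=CC(C)(C)[C@@H]1COC(C)=O
F3 | step 6 | (4R)-4-(hydroxymethyl)-N-methoxy-N,3,3,5-tetramethylcyclohepta-1,5-diene-1-carboxamide | CC1=CCC(C(=O)N(C)OC)=CC(C)(C)[C@@H]1CO
F4 | step 6 | 1-[(4R)-4-(hydroxymethyl)-3,3,5-trimethylcyclohepta-1,5-dien-1-yl]prop-2-en-1-one | CC1=CCC(C(=O)C=C)=CC(C)(C)[C@@H]1CO
F5 | step 6 | (5R)-5-(hydroxymethyl)-4,4,6-trimethyl-3,4,5,8-tetrahydroazulen-1(2H)-one | CC1=CCC2=C(CCC2=O)C(C)(C)[C@@H]1CO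
F6 | step 18 | (5aR,9aR)-3-bromo-2,2,5a-trimethyloctahydro-1-benzoxepin-6(2H)-one (C23 epimers) | O=C1[C@]2(C)CCC(Br)C(C)(C)O[C@@H]2CCC1
F7 | step 22 | C18 epimer of 32 (5aS,6R,9aR) | CC1=CC[C@H]2[C@H](CC[C@]2(C)O)C(C)(C)[C@@H]1CC[C@@H]1[C@]2(C)CCC(O)C(C)(C)O[C@@H]2CCC1=O
F8 | step 22 | tris(trimethylsilyl) compound: C18=C32 silyl enol ether of 32 with C9 and C23 trimethylsilyl ethers | CC1=CC[C@H]2[C@H](CC[C@]2(C)O[Si](C)(C)C)C(C)(C)[C@@H]1CCC1=C(O[Si](C)(C)C)CC[C@H]2OC(C)(C)C(O[Si](C)(C)C)CC[C@@]12C
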